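**Retrosynthetic overview** (cyclopentane numbering: C1 = aryl-bearing CH, C2 = CMe2, C3 = CH2, C4 = isopropenyl-bearing CH, C5 = CH2)

1. Target ⇐ tricyclic hemiacetal by Rh-mediated decarbonylation. In the hemiacetal, C5 still carries one extra carbon (a masked CHO) tied to the ortho phenol oxygen as a dihydropyran ring, a temporary tether that is not in the target.
2. Hemiacetal ⇐ α-quaternary aldehyde + 2,4,6-trihydroxybenzophenone by domino Knoevenagel condensation / intramolecular oxa-Diels–Alder reaction of an o-quinone methide with its tethered silyl enol ether. One operation forms the aryl–C1 bond, the C1–C5 ring bond (cyclopentane), the O–C bond of the tether and the C1 stereocentre.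
3. Enabling feature: C1 is benzylic and ortho to a phenolic OH of the phloroglucinol ring, so it can be the exocyclic carbon of an o-quinone methide (O=C–C=C1 oxadiene). Its neighbour C2 is quaternary (the aldehyde cannot enolise, the methide cannot tautomerise), and its other neighbour C5 is a bare CH2 that can carry a traceless formyl carbon.
4. Aldehyde ⇐ (S)-lavandulol (Evans deconjugative alkylation). Its CH2OH becomes C3 and alkylates isobutyronitrile (C2 with both methyls, nitrile carbon = C1); its prenyl group is cut to C5–CHO and masked as a silyl enol ether; its stereocentre is C4.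
5. Ring order: both benzene rings are bought; the temporary dihydropyran and the cyclopentane close together in the key step, the cyclopentane being the last ring of the skeleton; the dihydropyran is excised in the last step.

Key step: step 10

Assumption: (S)-lavandulol is made rather than bought, since the racemate and the (R)-enantiomer are taken to be the usual articles of commerce. The cycloadduct is drawn closed through the 4-OH of the benzophenone (para to the benzoyl group); closure through the 2-OH would give a regioisomeric acetal that ends in the same target.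

Step 1
Reactants: 1 (S)-4-benzyloxazolidin-2-one; 2 3-methylbut-2-enoyl chloride
Product: 3 (S)-4-benzyl-3-(3-methylbut-2-enoyl)oxazolidin-2-one
Conditions: n-BuLi, THF, −78 °C; then 2, −78 → 0 °C
Reagents that add atoms: none
Why: N-Acylation of the lithiated oxazolidinone by the acid chloride (standard attachment of an Evans auxiliary) should proceed cleanly and creates no stereocentre.

Step 2
Reactants: 3 (S)-4-benzyl-3-(3-methylbut-2-enoyl)oxazolidin-2-one; 4 prenyl bromide
Product: 5 (S)-4-benzyl-3-[(S)-5-methyl-2-(prop-1-en-2-yl)hex-4-enoyl]oxazolidin-2-one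
Conditions: NaHMDS, THF, −78 °C; then 4, −78 → −30 °C
Reagents that add atoms: none
Why: NaHMDS removes a γ-proton of the senecioyl imide to give the sodium-chelated Z-dienolate, which should be alkylated at Cα on the face opposite to the benzyl group (Evans asymmetric alkylation in its deconjugative form), so that the new stereocentre is S and the isopropenyl group is released from the conjugated system.

Step 3
Reactants: 5 (S)-4-benzyl-3-[(S)-5-methyl-2-(prop-1-en-2-yl)hex-4-enoyl]oxazolidin-2-one
Product: 6 (S)-lavandulol
Conditions: LiBH4, H2O (1 equiv), Et2O, 0 °C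
Reagents that add atoms: none
Why: Reductive cleavage of the N-acyloxazolidinone by LiBH4/H2O should give the primary alcohol and the recoverable auxiliary without touching the alkenes or the α-stereocentre, which is no longer acidic after reduction.

Step 4
Reactants: 6 (S)-lavandulol
Product: 7 (S)-3-(iodomethyl)-2,6-dimethylhepta-1,5-diene
Conditions: I2, PPh3, imidazole, CH2Cl2, 0 °C → rt
Reagents that add atoms: iodine, II
Why: Appel-type iodination of the primary alcohol should proceed by SN2 at the CH2 group and leaves the adjacent stereocentre untouched.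

Step 5
Reactants: 7 (S)-3-(iodomethyl)-2,6-dimethylhepta-1,5-diene; 8 isobutyronitrile
Product: 9 (R)-2,2,7-trimethyl-4-(prop-1-en-2-yl)oct-6-enenitrile
Conditions: 8, LDA, THF, −78 °C; then 7, DMPU, −78 °C → rt
Reagents that add atoms: none
Why: The lithiated tertiary nitrile is a small, weakly basic and strongly nucleophilic carbanion, so SN2 alkylation by the β-branched primary iodide (nitrile α-alkylation) should install the quaternary carbon that becomes C2 and the nitrile carbon that becomes C1, with the stereocentre only a spectator.

Step 6
Reactants: 9 (R)-2,2,7-trimethyl-4-(prop-1-en-2-yl)oct-6-enenitrile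
Product: 10 5-(3,3-dimethyloxiran-2-yl)-2,2-dimethyl-4-(prop-1-en-2-yl)pentanenitrile (both oxirane epimers)
Conditions: mCPBA (1.05 equiv), CH2Cl2, 0 °C
Reagents that add atoms: mCPBA, O=C(OO)c1cccc(Cl)c1
Why: Prilezhaev epoxidation with one equivalent of peracid should pick the electron-rich trisubstituted alkene over the 1,1-disubstituted isopropenyl group, and the new oxirane stereocentre, formed unselectively, is erased in step 7.

Step 7
Reactants: 10 5-(3,3-dimethyloxiran-2-yl)-2,2-dimethyl-4-(prop-1-en-2-yl)pentanenitrile
Product: 11 (S)-2,2-dimethyl-6-oxo-4-(prop-1-en-2-yl)hexanenitrile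
Conditions: H5IO6, THF–H2O, 0 °C → rt
Reagents that add atoms: none
Why: Periodic acid should open the oxirane and cleave its C–C bond in the same flask (glycol-type oxidative cleavage), releasing acetone and the aldehyde that holds C5 and the future traceless carbon, with no epimerisable centre involved.

Step 8
Reactants: 11 (S)-2,2-dimethyl-6-oxo-4-(prop-1-en-2-yl)hexanenitrile
Product: 12 (S,Z)-2,2-dimethyl-4-(prop-1-en-2-yl)-6-[(triisopropylsilyl)oxy]hex-5-enenitrile
Conditions: TIPSOTf, Et3N, CH2Cl2, 0 °C → rt
Reagents that add atoms: triisopropylsilyl triflate, CC(C)[Si](OS(=O)(=O)C(F)(F)F)(C(C)C)C(C)C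
Why: Soft enolisation with a silyl triflate and Et3N should O-silylate the only enolisable carbonyl group to the mainly Z-configured silyl enol ether, which masks the aldehyde during step 9 and is the dienophile of step 10.

Step 9
Reactants: 12 (S,Z)-2,2-dimethyl-4-(prop-1-en-2-yl)-6-[(triisopropylsilyl)oxy]hex-5-enenitrile
Product: 13 (S,Z)-2,2-dimethyl-4-(prop-1-en-2-yl)-6-[(triisopropylsilyl)oxy]hex-5-enal
Conditions: DIBAL-H, toluene, −78 °C; then aq. Rochelle salt, rt
Reagents that add atoms: water, O
Why: DIBAL-H should transfer only one hydride to the hindered nitrile (partial reduction of a nitrile to an aldehyde), and buffered aqueous work-up then delivers the α-quaternary aldehyde while the silyl enol ether and both alkenes are left alone.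

Step 10
Reactants: 13 (S,Z)-2,2-dimethyl-4-(prop-1-en-2-yl)-6-[(triisopropylsilyl)oxy]hex-5-enal; 14 2,4,6-trihydroxybenzophenone
Product: 17 tricyclic hemiacetal [(3S,3aR,4S,9bR)-4,7,9-trihydroxy-1,1-dimethyl-3-(prop-1-en-2-yl)-1,2,3,3a,4,9b-hexahydrocyclopenta[c]chromen-8-yl](phenyl)methanone (one anomer drawn), via o-quinone methide 15 (not isolated), via silyl acetal 16 (not isolated)
Conditions: EDDA (20 mol%), 4 Å MS, MeCN–toluene, 60 °C; then TBAF, AcOH, THF, 0 °C
Reagents that add atoms: none
Why: Under ammonium acetate catalysis the non-enolisable aldehyde 13 should condense with the nucleophilic C3–H of 14 (Knoevenagel-type condensation, loss of water) to the E-configured o-quinone methide 15, whose O=C–C=C oxadiene is trapped by the tethered electron-rich silyl enol ether in an inverse-electron-demand oxa-Diels–Alder reaction; the closest known reaction type is the domino Knoevenagel/hetero-Diels–Alder sequence of aldehydes that carry a tethered alkene, together with the cycloadditions of phenol-derived o-quinone methides with enol ethers. The cyclopentane is closed by the C1–C5 bond in a 5-exo mode with respect to the exocyclic methide C=C (fused mode, three-atom tether, helped by the gem-dimethyl group), and the temporary dihydropyran is closed by the O–C bond in the same asynchronous event, the polarity (methide carbon to the β-carbon of the enol ether, oxygen to the oxygenated carbon) fixing the regiochemistry. The short tether allows only a cis ring fusion, so the aryl carbon and the acetal carbon end up cis on the cyclopentane, and the existing C4 stereocentre steers the face of the dienophile: its hydrogen eclipses the enol ether (A1,3 strain with the Z-silyloxy group) and the isopropenyl group points to the convex side, away from the forming pyran, which should make C1 R and place aryl and isopropenyl trans. The step needs chemoselectivity of the methide for the enol ether over the isopropenyl group, secured by the far higher nucleophilicity of the enol ether and by five- versus six-membered closure, and it needs 13 to act only as the electrophile, secured by its quaternary α-carbon (no enamine, no aldol, no tautomerisation of 15 to a vinylphenol). The configuration at the acetal carbon, the E/Z ratio of the enol ether and the choice of the 2-OH or 4-OH of 14 as pyran oxygen do not matter, because fluoride/AcOH turns every such isomer of 16 into a hemiacetal of type 17 and step 11 removes the acetal carbon and frees the phenol.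

Step 11
Reactants: 17 tricyclic hemiacetal
Product: 18 [3-[(1R,4R)-2,2-dimethyl-4-(prop-1-en-2-yl)cyclopentyl]-2,4,6-trihydroxyphenyl](phenyl)methanone (CNP0143418.1)
Conditions: RhCl(PPh3)3 (1.2 equiv), PhCN, 130 °C
Reagents that add atoms: none
Why: Tsuji–Wilkinson decarbonylation acts on the hydroxy-aldehyde tautomer of hemiacetal 17: oxidative addition of the formyl C–H bond, CO extrusion and C–H reductive elimination should turn the formyl-bearing carbon into the C5 methylene and free the phenol, the trans arrangement of formyl and isopropenyl groups on the ring disfavouring intramolecular hydroacylation, and no stereocentre of the target is touched.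

**Compound list**

1 | (S)-4-benzyloxazolidin-2-one | O=C1OC[C@H](Cc2ccccc2)N1 | starting material
2 | 3-methylbut-2-enoyl chloride | CC(C)=CC(Cl)=O | starting material
3 | (S)-4-benzyl-3-(3-methylbut-2-enoyl)oxazolidin-2-one | CC(C)=CC(=O)N1C(=O)OC[C@@H]1Cc1ccccc1 | intermediate
4 | prenyl bromide (1-bromo-3-methylbut-2-ene) | CC(C)=CCBr | starting material
5 | (S)-4-benzyl-3-[(S)-5-methyl-2-(prop-1-en-2-yl)hex-4-enoyl]oxazolidin-2-one | C=C(C)[C@@H](C(=O)N1C(=O)OC[C@@H]1Cc1ccccc1)CC=C(C)C | intermediate
6 | (S)-lavandulol, (S)-5-methyl-2-(prop-1-en-2-yl)hex-4-en-1-ol | C=C(C)[C@@H](CO)CC=C(C)C | intermediate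
7 | (S)-3-(iodomethyl)-2,6-dimethylhepta-1,5-diene | C=C(C)[C@@H](CI)CC=C(C)C | intermediate
8 | isobutyronitrile | CC(C)C#N | starting material
9 | (R)-2,2,7-trimethyl-4-(prop-1-en-2-yl)oct-6-enenitrile | C=C(C)[C@@H](CC(C)(C)C#N)CC=C(C)C | intermediate
10 | 5-(3,3-dimethyloxiran-2-yl)-2,2-dimethyl-4-(prop-1-en-2-yl)pentanenitrile, C4 as in 9, both oxirane epimers | C=C(C)[C@@H](CC(C)(C)C#N)CC1OC1(C)C | intermediate
11 | (S)-2,2-dimethyl-6-oxo-4-(prop-1-en-2-yl)hexanenitrile | C=C(C)[C@@H](CC(C)(C)C#N)CC=O | intermediate
12 | (S,Z)-2,2-dimethyl-4-(prop-1-en-2-yl)-6-[(triisopropylsilyl)oxy]hex-5-enenitrile | C=C(C)[C@@H](CC(C)(C)C#N)/C=C\O[Si](C(C)C)(C(C)C)C(C)C | intermediate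
13 | (S,Z)-2,2-dimethyl-4-(prop-1-en-2-yl)-6-[(triisopropylsilyl)oxy]hex-5-enal | C=C(C)[C@@H](CC(C)(C)C=O)/C=C\O[Si](C(C)C)(C(C)C)C(C)C | intermediate
14 | 2,4,6-trihydroxybenzophenone | O=C(c1ccccc1)c1c(O)cc(O)cc1O | starting material
15 | o-quinone methide (not isolated): E-alkylidene cyclohexadienone from 13 and C3 of 14, side-chain stereocentre S | C=C(C)[C@@H](CC(C)(C)/C=C1/C(=O)C=C(O)C(C(=O)c2ccccc2)=C1O)/C=C\O[Si](C(C)C)(C(C)C)C(C)C | intermediate
16 | silyl acetal (not isolated): [(3S,3aR,4R,9bR)-7,9-dihydroxy-1,1-dimethyl-3-(prop-1-en-2-yl)-4-[(triisopropylsilyl)oxy]-1,2,3,3a,4,9b-hexahydrocyclopenta[c]chromen-8-yl](phenyl)methanone; 3a,9b-cis-fused, isopropenyl trans to C4 | C=C(C)[C@@H]1[C@H]2[C@@H](O[Si](C(C)C)(C(C)C)C(C)C)Oc3cc(O)c(C(=O)c4ccccc4)c(O)c3[C@H]2C(C)(C)C1 | intermediate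
17 | tricyclic hemiacetal: [(3S,3aR,4S,9bR)-4,7,9-trihydroxy-1,1-dimethyl-3-(prop-1-en-2-yl)-1,2,3,3a,4,9b-hexahydrocyclopenta[c]chromen-8-yl](phenyl)methanone; anomeric mixture, one anomer drawn | C=C(C)[C@@H]1[C@H]2[C@@H](O)Oc3cc(O)c(C(=O)c4ccccc4)c(O)c3[C@H]2C(C)(C)C1 | intermediate
18 | [3-[(1R,4R)-2,2-dimethyl-4-(prop-1-en-2-yl)cyclopentyl]-2,4,6-trihydroxyphenyl](phenyl)methanone; aryl and isopropenyl trans | C=C(C)[C@@H]1C[C@@H](c2c(O)cc(O)c(C(=O)c3ccccc3)c2O)C(C)(C)C1 | target

**Step count:** 11 steps in total. **Longest linear sequence:** 11 steps (fully linear from 1).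

**Steps most likely to fail, with fallbacks**

Step 10. The silyl enol ether may be lost by protodesilylation, or captured by the iminium ion of 13, before the slow condensation of the neopentyl-type aldehyde with the arene has occurred; a second alkylation of 14 is also possible. The fallback separates arene–aldehyde bond formation from methide release and uses no amine. It sets out from 13 and 14 and comes back at 17. Heating 13, 14 and phenylboronic acid with catalytic propionic acid in toluene under water removal should give the boron-templated ortho-hydroxyalkylation product, the 2-phenyl-4H-1,3,2-benzodioxaborin F1. Thermolysis of F1 in toluene at 140 °C should release the same o-quinone methide 15 under neutral conditions; this cyclises to 16, and TBAF/AcOH then gives 17.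

Step 11. Entry of rhodium may be slow because 17 rests as the hemiacetal; β-hydride elimination from the secondary alkyl rhodium hydride and migration of the isopropenyl double bond are the other loss channels. The fallback leads from 17 directly to 18 and replaces the organometallic path by a radical chain: tert-dodecanethiol (catalyst), di-tert-butyl peroxide, chlorobenzene, 130 °C. A thiyl radical abstracts the formyl hydrogen of the open-chain tautomer, the acyl radical loses CO, and the secondary cyclopentyl radical is reduced by the thiol. No new compound is isolated.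

Step 9. Hydrolysis of the hindered reduction product may be incomplete under the mild work-up that the silyl enol ether demands, or the enol ether may be lost if the work-up is made more acidic. The fallback reduces the nitrile before the enol ether exists and relies on chemoselective enolisation. It sets out from 9 and comes back at 13. DIBAL-H reduction of 9 with ordinary acidic work-up should give (R)-2,2,7-trimethyl-4-(prop-1-en-2-yl)oct-6-enal F2. Dimethyldioxirane should epoxidise its trisubstituted alkene without Baeyer–Villiger attack on the aldehyde, giving epoxy aldehyde F3. Periodic acid should cleave F3 to (S)-2,2-dimethyl-4-(prop-1-en-2-yl)hexanedial F4. TIPSOTf/Et3N can silylate only the enolisable aldehyde of F4, which gives 13.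

**Further compounds**

F1 | step 10 | [5,7-dihydroxy-4-[(S,Z)-2-methyl-4-(prop-1-en-2-yl)-6-[(triisopropylsilyl)oxy]hex-5-en-2-yl]-2-phenyl-4H-benzo[d][1,3,2]dioxaborinin-6-yl](phenyl)methanone, both C4 epimers | C=C(C)[C@@H](CC(C)(C)C1OB(c2ccccc2)Oc2cc(O)c(C(=O)c3ccccc3)c(O)c21)/C=C\O[Si](C(C)C)(C(C)C)C(C)C
F0 | step 11 | none | none
F2 | step 9 | (R)-2,2,7-trimethyl-4-(prop-1-en-2-yl)oct-6-enal | C=C(C)[C@@H](CC(C)(C)C=O)CC=C(C)C
F3 | step 9 | 5-(3,3-dimethyloxiran-2-yl)-2,2-dimethyl-4-(prop-1-en-2-yl)pentanal, both oxirane epimers | C=C(C)[C@@H](CC(C)(C)C=O)CC1OC1(C)C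
F4 | step 9 | (S)-2,2-dimethyl-4-(prop-1-en-2-yl)hexanedial | C=C(C)[C@@H](CC(C)(C)C=O)CC=O
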